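## Retrosynthetic overview

1. Carotenoid numbering is used: ring C1 = CMe2, C2 and C3 = carbinols, C4 = CH2, C5=C6 = ring alkene, chain C7–C15. Primes mark the sulfated half (ring B); the other ring is ring A. In both six-membered rings, carbinol C2 lies between carbinol C3 and the quaternary C1, which is bonded to alkene carbon C6. The array C6–C1(Me2)–C2(OH) is what remains when a C1–C2 epoxide is opened at C1 onto a C5=C6 alkene. O3 is allylic to the earlier C1=C2 alkene and can steer that epoxidation.
2. C40 = C10 + C20 + C10. Wittig cuts at C7=C8 and C7'=C8' lead to crocetindial and two ring phosphonium salts that differ only at O3 (TES for ring B, TBS for ring A). O3' is unmasked alone and sulfated, and the remaining silyl groups leave last.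
3. Both salts come from one ring synthesis. C1–C6 is closed by a Cp2TiCl radical cyclisation of an acyclic (E)-5-silyloxy-6,7-epoxygeranyl acetate. The exocyclic alkene is then moved into C5=C6 through the C7 aldehyde.
4. In the acyclic precursor, C3–C4 comes from a catalytic asymmetric vinylogous Mukaiyama aldol of the senecioate dienolate with prenal (sets C3). C2 comes from a hydroxyl-directed epoxidation under A(1,3) control.
5. Ring order: step 7 is the only ring-forming event, and the six-membered ring is made once and used twice. Ring B is joined to the C20 chain in step 15 and ring A in step 16.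

Key step: step 7

Remark: the target is drawn as the free hydrogen sulfate, so the sulfate is carried as its pyridinium salt and the acid form is released only in the last operation, to be kept cold or converted into a salt for storage.

## Route

Step 1
Reactants: 1 methyl senecioate (methyl 3-methylbut-2-enoate)
Product: 3 tert-butyl[(1-methoxy-3-methylbuta-1,3-dien-1-yl)oxy]dimethylsilane (silyl dienolate), via lithium dienolate 2 (not isolated)
Conditions: LiN(iPr)2, THF, −78 °C; then TBSCl, DMPU, −78 °C to rt
Reagents that add atoms: TBSCl, CC(C)(C)[Si](C)(C)Cl; LiN(iPr)2, [Li+].CC(C)[N-]C(C)C (lithium of 2 only)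
Why: Kinetic γ-deprotonation of the senecioate gives the extended lithium dienolate, which the hard silyl chloride traps on oxygen in the presence of DMPU (silyl ketene acetal formation).

Step 2
Reactants: 3 silyl dienolate; 4 prenal (3-methylbut-2-enal)
Product: 5 methyl (2E,5R)-5-hydroxy-3,7-dimethylocta-2,6-dienoate
Conditions: SiCl4 (1.1 equiv), (R,R)-bisphosphoramide (two cyclic P(=O) triamide units built on N,N'-dimethyl-1,1'-binaphthyl-2,2'-diamine, linked by MeN(CH2)5NMe; 2 mol %), iPr2NEt (10 mol %), CH2Cl2, −78 °C; cold aq NaHCO3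
Reagents that add atoms: none
Why: Vinylogous Mukaiyama aldol with Lewis-base-activated SiCl4, in which the phosphoramide-bound trichlorosilyl cation binds prenal and leaves its Re face open to the unhindered γ-carbon of 3, setting C3 (octadienoate C5) as R and giving the E-enoate through the extended s-trans dienolate, while any Z-isomer would lactonise and be removed on silica; the catalyst antipode is the one expected to give Re-face attack on conjugated aldehydes, and the assignment would be confirmed on 5 by Mosher ester analysis.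

Step 3
Reactants: 5 aldol product
Product: 6 methyl (2E,5R)-5-[(2S)-3,3-dimethyloxiran-2-yl]-5-hydroxy-3-methylpent-2-enoate (threo epoxy alcohol)
Conditions: mCPBA (1.05 equiv), solid NaHCO3, CH2Cl2, 0 °C
Reagents that add atoms: mCPBA, OOC(=O)c1cccc(Cl)c1
Why: Hydroxyl-directed peracid epoxidation, in which the electron-poor enoate is inert and the Z-methyl group of the electron-rich C1=C2 alkene forces the C3–H bond into the alkene plane (A(1,3) strain), so the hydrogen-bonded peracid reaches the face that carries O3 and gives the threo epoxy alcohol with C2 as S, the arrangement that becomes the trans-2,3-diol.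

Step 4
Reactants: 6 epoxy alcohol
Product: 7 methyl (2E,5R)-5-[(2S)-3,3-dimethyloxiran-2-yl]-3-methyl-5-(triethylsilyloxy)pent-2-enoate
Conditions: TESCl, imidazole, DMAP (cat.), CH2Cl2, 0 °C
Reagents that add atoms: TESCl, CC[Si](Cl)(CC)CC
Why: Standard silylation under imidazole conditions, which are too weakly basic for a Payne rearrangement, with TES chosen because it can later be removed in the presence of TBS.

Step 5
Reactants: 7 silylated epoxy ester
Product: 8 (2E,5R)-5-[(2S)-3,3-dimethyloxiran-2-yl]-3-methyl-5-(triethylsilyloxy)pent-2-en-1-ol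
Conditions: iBu2AlH (2.3 equiv), CH2Cl2, −78 °C; aq potassium sodium tartrate
Reagents that add atoms: none
Why: iBu2AlH reduces the conjugated ester in 1,2-fashion at −78 °C without touching the trisubstituted epoxide or the silyl ether, and the ester must go because an enoate would draw a nucleophilic radical to C5 instead of C6.

Step 6
Reactants: 8 allylic alcohol
Product: 9 (2E,5R,6S)-6,7-epoxy-5-(triethylsilyloxy)geranyl acetate (cyclisation precursor)
Conditions: Ac2O, pyridine, DMAP (cat.), CH2Cl2, 0 °C to rt
Reagents that add atoms: acetic anhydride, CC(=O)OC(C)=O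
Why: Routine DMAP-catalysed acetylation caps the primary alcohol, which would otherwise bind and consume the oxophilic titanium reagent.

Step 7
Reactants: 9 epoxy allylic acetate
Product: 10 [(1R,3R,4R)-3-hydroxy-2,2-dimethyl-6-methylidene-4-(triethylsilyloxy)cyclohexyl]methyl acetate (carotenoid numbering 2R,3R,6R)
Conditions: Cp2TiCl2 (2.5 equiv), Mn dust (8 equiv), degassed THF, rt, 15 min (green Cp2TiCl); slow addition of 9 (final 0.02 M), rt; aq NaH2PO4
Reagents that add atoms: none
Why: Cp2TiCl (trivalent titanium, made in the flask) binds the epoxide oxygen and transfers one electron, which breaks the C1–O bond to give the tertiary C1 radical while the C2–O bond, and with it the configuration relayed from C3, stays intact. The radical adds to C6 of the trisubstituted alkene (6-endo-trig, closing the ring C1–C6) to give the tertiary C5 radical, which a second Cp2TiCl captures and which then loses Cp2Ti(H)Cl by β-hydride elimination towards the methyl group, leaving the exocyclic C5 methylene, and the mild aqueous work-up frees the C2 hydroxyl. The closest known reaction is the Cp2TiCl cyclisation of 6,7-epoxygeranyl acetate and of higher epoxypolyprenyl acetates, from which 9 differs only by the C3 silyloxy group. The new stereocentre C6 is set by a chair transition state in which O2, O3 and, because the alkene is E, the C7 acetoxymethyl arm are all equatorial, and since C6 is erased in step 10 its control is not critical. The step needs 6-endo over 5-exo closure and cyclisation over deoxygenation or disproportionation of the C1 radical: attack at the CH carbon C6 avoids two adjacent quaternary carbons and delivers the more stable tertiary radical, the allylic acetate leaves the alkene electronically unbiased, and the crowded tertiary C1 radical is captured only slowly by the bulky titanium reagent, helped by slow addition at high dilution.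

Step 8
Reactants: 10 cyclised hydroxy acetate
Product: 11 [(1R,3R,4R)-3-(tert-butyldimethylsilyloxy)-2,2-dimethyl-6-methylidene-4-(triethylsilyloxy)cyclohexyl]methyl acetate
Conditions: TBSOTf (1.5 equiv), 2,6-lutidine (3 equiv), CH2Cl2, 0 °C to rt
Reagents that add atoms: TBSOTf, CC(C)(C)[Si](C)(C)OS(=O)(=O)C(F)(F)F
Why: The hindered neopentyl-type C2 hydroxyl needs the reactive silyl triflate, and 2,6-lutidine keeps the medium non-acidic so that the TES ether, the acetate and the exocyclic alkene survive.

Step 9
Reactants: 11 bis-silyl acetate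
Product: 12 [(1R,3R,4R)-3-(tert-butyldimethylsilyloxy)-2,2-dimethyl-6-methylidene-4-(triethylsilyloxy)cyclohexyl]methanol
Conditions: K2CO3 (0.3 equiv), MeOH, 0 °C to rt
Reagents that add atoms: none
Why: Base-catalysed transesterification removes the primary acetate under conditions that secondary TES and TBS ethers tolerate.

Step 10
Reactants: 12 primary alcohol
Product: 14 (4R,5R)-5-(tert-butyldimethylsilyloxy)-2,6,6-trimethyl-4-(triethylsilyloxy)cyclohex-1-ene-1-carbaldehyde, via exocyclic-alkene aldehyde 13 (not isolated)
Conditions: Dess–Martin periodinane, NaHCO3, CH2Cl2, 0 °C to rt; filter; then DBU (0.2 equiv), CH2Cl2, 0 °C to rt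
Reagents that add atoms: none
Why: Dess–Martin oxidation gives the β,γ-unsaturated aldehyde, whose doubly activated C6–H is removed by catalytic DBU to a dienolate that is reprotonated at the exocyclic CH2, which moves the alkene into the conjugated tetrasubstituted C5=C6 position and erases C6, while the weak base and short contact time are meant to avoid γ-deprotonation at C4 of 14 and vinylogous loss of the C3 silyloxy group.

Step 11
Reactants: 14 conjugated aldehyde
Product: 15 [(4R,5R)-5-(tert-butyldimethylsilyloxy)-2,6,6-trimethyl-4-(triethylsilyloxy)cyclohex-1-en-1-yl]methanol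
Conditions: iBu2AlH (1.2 equiv), CH2Cl2, −78 °C; aq potassium sodium tartrate
Reagents that add atoms: none
Why: 1,2-Reduction of the hindered enal by iBu2AlH, which is neutral towards both silyl ethers, gives the β-cyclogeraniol-type allylic alcohol.

Step 12
Reactants: 15 allylic alcohol
Product: 17 {[(4R,5R)-5-(tert-butyldimethylsilyloxy)-2,6,6-trimethyl-4-(triethylsilyloxy)cyclohex-1-en-1-yl]methyl}triphenylphosphonium bromide (ring B salt), via allylic bromide 16 (not isolated)
Conditions: CBr4 (1.2 equiv), PPh3 (2.5 equiv), 2,6-lutidine (0.2 equiv), CH2Cl2, 0 °C to rt, 16 h; trituration with hexane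
Reagents that add atoms: CBr4, BrC(Br)(Br)Br; PPh3, c1ccc(cc1)P(c1ccccc1)c1ccccc1
Why: Appel bromination under neutral conditions spares the acid-labile TES ether, and the primary allylic bromide is quaternised in the same flask by the excess PPh3 (SN2), as known for β-cyclogeranyl bromide.

Step 13
Reactants: 17 ring B salt (one portion)
Product: 18 {[(4R,5R)-5-(tert-butyldimethylsilyloxy)-4-hydroxy-2,6,6-trimethylcyclohex-1-en-1-yl]methyl}triphenylphosphonium bromide
Conditions: aq HBr (5 mol %), MeOH, 0 °C
Reagents that add atoms: none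
Why: Acid-catalysed methanolysis cleaves the unhindered secondary TES ether far faster than the TBS ether at the neopentyl-type C2 position, and HBr introduces no foreign counter-ion.

Step 14
Reactants: 18 hydroxy salt
Product: 19 {[(4R,5R)-4,5-bis(tert-butyldimethylsilyloxy)-2,6,6-trimethylcyclohex-1-en-1-yl]methyl}triphenylphosphonium bromide (ring A salt)
Conditions: TBSCl, imidazole, DMF, rt; CH2Cl2 extract washed with aq NaBr
Reagents that add atoms: TBSCl, CC(C)(C)[Si](C)(C)Cl; NaBr, [Na+].[Br-] (keeps bromide as the counter-ion)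
Why: Standard imidazole-promoted silylation of the free C3 hydroxyl, in which a possible TBS shift between O2 and O3 is harmless because both oxygens end up as TBS ethers.

Step 15
Reactants: 17 ring B salt; 20 crocetindial (C20 dialdehyde, 3 equiv)
Product: 22 C30 aldehyde (ring B joined through an E C7'=C8' alkene to the all-E chain with the formyl group at C8), via ring B ylide 21 (not isolated)
Conditions: 17, NaN(SiMe3)2 (1.0 equiv), THF, −78 to 0 °C; cannulated into 20, CH2Cl2–THF, −30 °C to rt, dark, Ar
Reagents that add atoms: none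
Why: Wittig olefination forms C7'=C8', where inverse addition of the ylide to an excess of the dialdehyde and the lower electrophilicity of the formyl group of 22 at the end of a longer polyene favour mono-olefination, and the clash of a Z-alkene with the C1' and C5' methyl groups favours the E-isomer.

Step 16
Reactants: 19 ring A salt (1.6 equiv); 22 C30 aldehyde
Product: 24 (all-E,2R,3R,2'R,3'R)-2,3,2'-tris(tert-butyldimethylsilyloxy)-3'-(triethylsilyloxy)-β,β-carotene, via ring A ylide 23 (not isolated)
Conditions: 19, NaN(SiMe3)2 (1.5 equiv), THF, −78 to 0 °C; then 22, THF, −78 °C to rt, dark, Ar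
Reagents that add atoms: none
Why: Second Wittig olefination (C7=C8), now with excess ylide on the single remaining formyl group and E-selective for the same steric reason, and any residual minor enantiomer of the ring building block ends up mainly in a diastereomer that can be separated at this stage.

Step 17
Reactants: 24 fully protected C40 carotenoid
Product: 25 (all-E,2R,3R,2'R,3'R)-2,3,2'-tris(tert-butyldimethylsilyloxy)-β,β-caroten-3'-ol
Conditions: PPTS (0.3 equiv), CH2Cl2–MeOH (2:1), 0 °C to rt, dark
Reagents that add atoms: none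
Why: Mild acid methanolysis distinguishes the TES ether from the three TBS ethers, is too weak to protonate the polyene and, being non-basic, does not trigger migration of the O2' silyl group to O3'.

Step 18
Reactants: 25 C40 mono-alcohol
Product: 26 pyridinium (all-E,2R,3R,2'R,3'R)-2,3,2'-tris(tert-butyldimethylsilyloxy)-β,β-caroten-3'-yl sulfate
Conditions: SO3·pyridine (5 equiv), pyridine, rt, dark, Ar
Reagents that add atoms: sulfur trioxide pyridine complex, O=S(=O)([O-])[n+]1ccccc1
Why: O-Sulfation of the only free hydroxyl with the SO3·pyridine complex, the standard method for carotenol sulfates, runs in a basic medium that harms neither the polyene nor the silyl ethers.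

Step 19
Reactants: 26 protected sulfate salt
Product: 28 (all-E,2R,3R,2'R,3'R)-2,3,2'-trihydroxy-β,β-caroten-3'-yl hydrogen sulfate (target), via target pyridinium salt 27 (not isolated)
Conditions: HF·pyridine, pyridine, THF, 0 °C to rt, polypropylene flask, dark; Me3SiOMe quench, concentrate; then sulfonic acid resin (H+ form), MeOH, 0 °C
Reagents that add atoms: none
Why: Buffered fluoride cleaves the Si–O bonds without touching the sulfate monoester anion and without generating a free C2' alkoxide that could displace the neighbouring sulfate, and a short cold pass over the sulfonic acid resin exchanges pyridinium for a proton.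

## Compound list

1 | methyl senecioate | CC(C)=CC(=O)OC | starting material
2 | lithium dienolate of 1 | C=C(C)C=C(OC)[O-].[Li+] | intermediate
3 | tert-butyl[(1-methoxy-3-methylbuta-1,3-dien-1-yl)oxy]dimethylsilane | C=C(C)C=C(OC)O[Si](C)(C)C(C)(C)C | intermediate
4 | prenal | CC(C)=CC=O | starting material
5 | methyl (2E,5R)-5-hydroxy-3,7-dimethylocta-2,6-dienoate | CC(C)=C[C@H](O)C/C(C)=C/C(=O)OC | intermediate
6 | methyl (2E,5R)-5-[(2S)-3,3-dimethyloxiran-2-yl]-5-hydroxy-3-methylpent-2-enoate | CC1(C)O[C@H]1[C@H](O)C/C(C)=C/C(=O)OC | intermediate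
7 | methyl (2E,5R)-5-[(2S)-3,3-dimethyloxiran-2-yl]-3-methyl-5-(triethylsilyloxy)pent-2-enoate | CC1(C)O[C@H]1[C@H](O[Si](CC)(CC)CC)C/C(C)=C/C(=O)OC | intermediate
8 | (2E,5R)-5-[(2S)-3,3-dimethyloxiran-2-yl]-3-methyl-5-(triethylsilyloxy)pent-2-en-1-ol | CC1(C)O[C@H]1[C@H](O[Si](CC)(CC)CC)C/C(C)=C/CO | intermediate
9 | (2E,5R,6S)-6,7-epoxy-5-(triethylsilyloxy)geranyl acetate | CC1(C)O[C@H]1[C@H](O[Si](CC)(CC)CC)C/C(C)=C/COC(C)=O | intermediate
10 | [(1R,3R,4R)-3-hydroxy-2,2-dimethyl-6-methylidene-4-(triethylsilyloxy)cyclohexyl]methyl acetate | CC1(C)[C@@H](O)[C@H](O[Si](CC)(CC)CC)CC(=C)[C@H]1COC(C)=O | intermediate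
11 | O2-TBS ether of 10 | CC1(C)[C@@H](O[Si](C)(C)C(C)(C)C)[C@H](O[Si](CC)(CC)CC)CC(=C)[C@H]1COC(C)=O | intermediate
12 | primary alcohol from 11 | CC1(C)[C@@H](O[Si](C)(C)C(C)(C)C)[C@H](O[Si](CC)(CC)CC)CC(=C)[C@H]1CO | intermediate
13 | (1R,3R,4R)-3-(tert-butyldimethylsilyloxy)-2,2-dimethyl-6-methylidene-4-(triethylsilyloxy)cyclohexane-1-carbaldehyde | CC1(C)[C@@H](O[Si](C)(C)C(C)(C)C)[C@H](O[Si](CC)(CC)CC)CC(=C)[C@H]1C=O | intermediate
14 | (4R,5R)-5-(tert-butyldimethylsilyloxy)-2,6,6-trimethyl-4-(triethylsilyloxy)cyclohex-1-ene-1-carbaldehyde | CC1=C(C=O)C(C)(C)[C@@H](O[Si](C)(C)C(C)(C)C)[C@H](O[Si](CC)(CC)CC)C1 | intermediate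
15 | allylic alcohol from 14 | CC1=C(CO)C(C)(C)[C@@H](O[Si](C)(C)C(C)(C)C)[C@H](O[Si](CC)(CC)CC)C1 | intermediate
16 | allylic bromide from 15 | CC1=C(CBr)C(C)(C)[C@@H](O[Si](C)(C)C(C)(C)C)[C@H](O[Si](CC)(CC)CC)C1 | intermediate
17 | ring B phosphonium bromide (O2 TBS, O3 TES) | CC1=C(C[P+](c2ccccc2)(c2ccccc2)c2ccccc2)C(C)(C)[C@@H](O[Si](C)(C)C(C)(C)C)[C@H](O[Si](CC)(CC)CC)C1.[Br-] | intermediate
18 | hydroxy phosphonium bromide (O2 TBS, O3 free) | CC1=C(C[P+](c2ccccc2)(c2ccccc2)c2ccccc2)C(C)(C)[C@@H](O[Si](C)(C)C(C)(C)C)[C@H](O)C1.[Br-] | intermediate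
19 | ring A phosphonium bromide (O2 TBS, O3 TBS) | CC1=C(C[P+](c2ccccc2)(c2ccccc2)c2ccccc2)C(C)(C)[C@@H](O[Si](C)(C)C(C)(C)C)[C@H](O[Si](C)(C)C(C)(C)C)C1.[Br-] | intermediate
20 | crocetindial | O=C/C(C)=C/C=C/C(C)=C/C=C/C=C(C)/C=C/C=C(C)/C=O | starting material
21 | ring B ylide | CC1=C(C=P(c2ccccc2)(c2ccccc2)c2ccccc2)C(C)(C)[C@@H](O[Si](C)(C)C(C)(C)C)[C@H](O[Si](CC)(CC)CC)C1 | intermediate
22 | C30 aldehyde carrying ring B | O=C/C(C)=C/C=C/C(C)=C/C=C/C=C(C)/C=C/C=C(C)/C=C/C1=C(C)C[C@@H](O[Si](CC)(CC)CC)[C@H](O[Si](C)(C)C(C)(C)C)C1(C)C | intermediate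
23 | ring A ylide | CC1=C(C=P(c2ccccc2)(c2ccccc2)c2ccccc2)C(C)(C)[C@@H](O[Si](C)(C)C(C)(C)C)[C@H](O[Si](C)(C)C(C)(C)C)C1 | intermediate
24 | fully protected C40 carotenoid (O2, O3, O2' TBS; O3' TES) | CC1=C(/C=C/C(C)=C/C=C/C(C)=C/C=C/C=C(C)/C=C/C=C(C)/C=C/C2=C(C)C[C@@H](O[Si](CC)(CC)CC)[C@H](O[Si](C)(C)C(C)(C)C)C2(C)C)C(C)(C)[C@@H](O[Si](C)(C)C(C)(C)C)[C@H](O[Si](C)(C)C(C)(C)C)C1 | intermediate
25 | C40 3'-alcohol (O2, O3, O2' TBS) | CC1=C(/C=C/C(C)=C/C=C/C(C)=C/C=C/C=C(C)/C=C/C=C(C)/C=C/C2=C(C)C[C@@H](O)[C@H](O[Si](C)(C)C(C)(C)C)C2(C)C)C(C)(C)[C@@H](O[Si](C)(C)C(C)(C)C)[C@H](O[Si](C)(C)C(C)(C)C)C1 | intermediate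
26 | pyridinium salt of the tris-TBS 3'-sulfate | CC1=C(/C=C/C(C)=C/C=C/C(C)=C/C=C/C=C(C)/C=C/C=C(C)/C=C/C2=C(C)C[C@@H](OS(=O)(=O)[O-])[C@H](O[Si](C)(C)C(C)(C)C)C2(C)C)C(C)(C)[C@@H](O[Si](C)(C)C(C)(C)C)[C@H](O[Si](C)(C)C(C)(C)C)C1.c1cc[nH+]cc1 | intermediate
27 | pyridinium salt of the target | CC1=C(/C=C/C(C)=C/C=C/C(C)=C/C=C/C=C(C)/C=C/C=C(C)/C=C/C2=C(C)C[C@@H](OS(=O)(=O)[O-])[C@H](O)C2(C)C)C(C)(C)[C@@H](O)[C@H](O)C1.c1cc[nH+]cc1 | intermediate
28 | (all-E,2R,3R,2'R,3'R)-2,3,2'-trihydroxy-β,β-caroten-3'-yl hydrogen sulfate | CC1=C(/C=C/C(C)=C/C=C/C(C)=C/C=C/C=C(C)/C=C/C=C(C)/C=C/C2=C(C)C[C@@H](OS(=O)(=O)O)[C@H](O)C2(C)C)C(C)(C)[C@@H](O)[C@H](O)C1 | target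

## Step count

Total step count: 19.
Longest linear sequence: 18 (steps 1–14, then 16–19). The branch through step 15 is 17 steps long.

## Steps most likely to fail

**Step 7.** The extra C3 silyloxy group crowds the chair. The tertiary C1 radical may therefore be lost to disproportionation, or to capture by a second titanium centre followed by deoxygenation, before it reaches C6.

- The fallback closes the same C1–C6 bond by a polar route with a stronger internal nucleophile. It sets out from 8 and comes back at 13.
- MnO2 in CH2Cl2 would oxidise 8 to the epoxy enal F1.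
- NaN(SiMe3)2 and TBSCl in THF at −78 °C would remove a proton from the C5 methyl group, which lies cis to the formyl group, and give the silyl dienol ether F2.
- MeAlCl2 in CH2Cl2 at −78 °C would ionise the C1–O bond. C6, the α-carbon of the dienol ether, would capture C1 in a six-membered closure, because attack through the terminal CH2 would need an eight-membered ring. This would give the cyclised hydroxy aldehyde F3, with the exocyclic methylene already in place.
- TBSOTf and 2,6-lutidine would then silylate O2 to give 13. The DBU treatment of step 10 carries 13 on to 14.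

**Step 2.** Three things may go wrong:

- enantioselectivity may be insufficient;
- control of the enoate geometry with the β-methyl dienolate may be incomplete;
- the prenyl-type allylic C3–O bond may ionise in the chlorosilane medium.

The fallback sets C3 by reagent control and builds the enoate afterwards. It sets out from 4 and comes back at 7.

- Brown methallylboration of 4 would be run with (+)-Ipc2B(CH2C(CH3)=CH2), made from (+)-Ipc2BOMe and CH2=C(CH3)CH2MgCl, in Et2O at −78 °C with NaOH/H2O2 work-up. It would attack the Re face and give (4R)-2,6-dimethylhepta-1,5-dien-4-ol F4.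
- One equivalent of mCPBA would epoxidise the more electron-rich, hydroxyl-directed trisubstituted alkene under the same A(1,3) control, giving the threo epoxy alcohol F5.
- TESCl and imidazole would give the silyl ether F6.
- Lemieux–Johnson cleavage (OsO4 cat., NaIO4, 2,6-lutidine, dioxane–water) of the remaining 1,1-disubstituted alkene would give the methyl ketone F7.
- Horner–Wadsworth–Emmons olefination with trimethyl phosphonoacetate and NaH in THF would give 7. The geometric selectivity is only moderate, so chromatographic purification of the E-isomer would be needed.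

**Step 19.** The hindered C2 and C2' TBS ethers may be cleaved incompletely under buffered fluoride. If the conditions are forced, the sulfate may be lost or the polyene degraded.

- The fallback removes all silicon before sulfur is introduced and relies on symmetry. It sets out from 24 and comes back at 27.
- Bu4NF in THF can be used unbuffered and with gentle warming because no sulfate is present. It would strip all four silyl groups and give the tetrol nostoxanthin F8.
- F8 is twofold-symmetric, so O3 and O3' are equivalent.
- Roughly one equivalent of SO3·pyridine in pyridine at 0 °C would sulfate the less hindered equatorial 3-hydroxyl in preference to the neopentyl-type 2-hydroxyl, giving 27.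
- Neutral unreacted tetrol is easily separated from the ionic product and recycled. The ion exchange of step 19 then gives 28.

## Further compounds

F1 | step 7 | (2E,5R)-5-[(2S)-3,3-dimethyloxiran-2-yl]-3-methyl-5-(triethylsilyloxy)pent-2-enal | CC1(C)O[C@H]1[C@H](O[Si](CC)(CC)CC)C/C(C)=C/C=O
F2 | step 7 | tert-butyldimethylsilyl dienol ether of F1 (1-silyloxy-3-methylidene diene) | CC1(C)O[C@H]1[C@H](O[Si](CC)(CC)CC)CC(=C)/C=C/O[Si](C)(C)C(C)(C)C
F3 | step 7 | (1R,3R,4R)-3-hydroxy-2,2-dimethyl-6-methylidene-4-(triethylsilyloxy)cyclohexane-1-carbaldehyde | CC1(C)[C@@H](O)[C@H](O[Si](CC)(CC)CC)CC(=C)[C@H]1C=O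
F4 | step 2 | (4R)-2,6-dimethylhepta-1,5-dien-4-ol | CC(C)=C[C@H](O)CC(C)=C
F5 | step 2 | (1R)-1-[(2S)-3,3-dimethyloxiran-2-yl]-3-methylbut-3-en-1-ol | CC1(C)O[C@H]1[C@H](O)CC(C)=C
F6 | step 2 | triethylsilyl ether of F5 | CC1(C)O[C@H]1[C@H](O[Si](CC)(CC)CC)CC(C)=C
F7 | step 2 | (4R)-4-[(2S)-3,3-dimethyloxiran-2-yl]-4-(triethylsilyloxy)butan-2-one | CC1(C)O[C@H]1[C@H](O[Si](CC)(CC)CC)CC(C)=O
F8 | step 19 | nostoxanthin, (all-E,2R,3R,2'R,3'R)-β,β-carotene-2,3,2',3'-tetrol | CC1=C(/C=C/C(C)=C/C=C/C(C)=C/C=C/C=C(C)/C=C/C=C(C)/C=C/C2=C(C)C[C@@H](O)[C@H](O)C2(C)C)C(C)(C)[C@@H](O)[C@H](O)C1
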